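Partner is charged above substrate in violet and red, but below it in teal and blue, and the reckoning starts from that sign.

| flask | substrate | partner | remark | time |
|---|---|---|---|---|
| south-east | 0.43 M | 0.468 M | run made earlier |  |
| violet | 0.39 M | 1.00 M |  | 4.0 min |
| teal | 1.2 M | 0.468 M |  | 4.0 min |
| blue | 1.2 M | 1.00 M |  | 4.0 min |
| red | 0.39 M | 0.468 M |  | 4.0 min |

- south-east (time / min: target / %): 0.200: 67.5; 0.417: 71.3; 1.00: 68.2; 2.50: 60.2

(standard deviation of a reading: 0.3 percentage points)



- the flasks by amount of target, in percent of the substrate charged, highest first, at 4.0 min (violet / teal / blue / red)
- the amount of target, in percent of the substrate charged of the flask you put first, at 4.0 min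
- the amount of target, in percent of the substrate charged of the flask you put last, at 4.0 min

The south-east target reaches 71.3% by 0.417 min and then sinks, so this reckoning takes substrate to pass quickly and target to be lost slowly afterwards. Let the fast step finish, one partner per substrate. Free partner F is then the stoichiometric excess, partner charge minus substrate charge: 0.0380 M in the south-east run. Between 1.00 min and 2.50 min its target falls at 0.0832 min⁻¹. That fall per molar of free partner is the loss constant κ = 0.0365 M⁻¹ s⁻¹. This is the weak link: as a share of the substrate charged, the fall from the peak reading already exceeds the excess, so if each target lost spends one partner, more partner stood free than F counts, and κ reads high.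

In teal and blue F is negative, so partner is the limiting reagent, and target is capped at 39.0% in teal and 83.3% in blue. Red has F = 0.0780 M; spent wholly on target, that amount takes the south-east peak reading down to about 51.3% in this reckoning for red. In violet target T and F fall together, so D = F − T holds at 0.220 M, and T/F shrinks as exp(−κDt). With target started at the whole substrate charge, that leaves 5.79% of target in violet at 4.0 min. This reckoning commits to blue, red, teal, violet, with blue somewhere under its cap and violet at 5.79%.

The forecast differs: violet > red > blue > teal, top 67%, low 28%, holding that "Violet first and teal last are secure".

The flasks give blue > red > teal > violet, top 71.7%, low 6.04%.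

    substrate → side product (k = 0.0290 s⁻¹)
    partner → decomposition product (k = 7.90 × 10⁻⁵ s⁻¹)
    substrate + partner → target (k = 0.540 M⁻¹ s⁻¹)
    partner + target → over-reaction product (k = 0.0310 M⁻¹ s⁻¹)

Violet's 6.04% stands beside the reckoned 5.79%. The weak link is reforged by letting substrate that becomes side product spend no partner. The neighbour is violet with 0.60 M of partner, and 12.1% of its substrate ends as side product. The reckoning therefore starts target at 0.343 M, D is −0.0855 M, and the same κ leaves 34.0%. That neighbour holds 36.7% of target at 4.00 min, with 51.2% as over-reaction product.

The readings were generated by integration for substances that don't exist; noise was put on by code.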